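The reading comes at 5.0 min, and in repeating this run I watch how much E has formed by then.

- midnight: J 20 mM; Q 30.0 mM; temperature 55 °C; time 5.0 min
- summer: J 20 mM; Q 30.0 mM; temperature 35 °C; time 5.0 min

    D → E (k1 = 0.018 s⁻¹, Ea1 = 80.0 kJ mol⁻¹)
    J + G → J.G (k2 = 6.6 M⁻¹ s⁻¹, Ea2 = 55.0 kJ mol⁻¹)
    J ⇌ G + D (K3 = 1.6 × 10⁻⁶ M, k3 = 0.024 s⁻¹, Ea3 = 73.0 kJ mol⁻¹, ΔH3 = −3.00 kJ mol⁻¹)
    Q + G → Q.G (k4 = 24 M⁻¹ s⁻¹, Ea4 = 37.0 kJ mol⁻¹)
    (constants at 35 °C)

- percent here means J units held: one J.G counts as two
- the list of constants is for 35 °C, to be carried to other temperatures by the activation energies and enthalpies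

- the best flask by amount of Q.G, in percent of the J charged; "all alike" if 1.5 percentage points covers them all (midnight / summer / all alike)
- amount of Q.G at the end, in percent of the J charged, midnight
- amount of Q.G at the end, in percent of the J charged, summer

1. J opens reversibly to G and D, and Q or J then catches G. In summer at the start, this capture, pseudo-first-order in G, runs at c = k_Q[Q] + k_J[J] = 0.852 s⁻¹. J's share of it is φ = 15.5 %.

2. I take [G][D] = K[J]. Each captured G leaves one D unpaired, which goes on to E, so a steady [D] needs k_D[D] = c[G]. Together these give [D] = √(K[J]c/k_D), which is 1.23 mM in summer.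

3. The assumption passes in summer: D returns G to J at 18.5 s⁻¹, far faster than capture. In summer I also reckon that D reaches its level in about 27.8 s, shorter than the run.

4. I call k_D[D] = √(k_D K[J]c) the throughput, the amount passing through G per minute, and in summer, reckoned on the charges, it is 1.33 mM min⁻¹. J falls at r(1+φ), since a capture by J spends a second J, and Q.G rises at r(1−φ).

5. For midnight, the logarithm of each speed-up scales with the activation energy, so the drain speeds up 6.71-fold. Then c = 2.22 s⁻¹, φ = 22.0 % and [D] = 0.741 mM, and the equilibrium holds there too. Reckoned on the charges, the midnight throughput is 5.37 mM min⁻¹.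

6. First answer: held for 5.0 min, that midnight throughput passes 26.9 mM, more than the 20 mM of J charged. So the first pass overshoots, and I go round again.

7. Second round: I put the mean [Q] and [J] of the first pass into c and φ, taking [J] to nil at midnight. This gives c = 0.759 s⁻¹ and φ = 14.0 % in summer, and c = 1.61 s⁻¹ and φ = 15.2 % at midnight.

8. At fixed c and φ the throughput goes with √[J], so √[J] falls on a straight line. Per minute, the root of the fraction of J left loses (1+φ)r/(2[J]), with [J] taken at the charge and r taken at that [J] and the new c. At the reading I reckon [J] = 13.5 mM in summer and 2.35 mM at midnight.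

9. Q.G is then 24.6 % of the J charged in summer and 65.0 % at midnight, so my best flask is midnight.

The forecast names midnight, with 62 % at midnight and 26 % in summer, holding that “the throughput is set by the D → E drain”. My midnight figure stands 3 percentage points above its figure, and my summer figure 1.4 points below.

The simulation gives midnight, with 62.4 % at midnight and 26.0 % in summer. The summer flask holds 5.18 mM of E at 5.00 min, which is 77.9 % of what the summer throughput reckoned on the charges, 1.33 mM min⁻¹, passes when held for 5.0 min.

Take the summer flask with 34 mM of J. Its throughput, reckoned on its charges, is 1.82 mM min⁻¹, faster than the same reckoning for summer, and J's share of capture at those charges is 23.8 %, so the first pass gives 20.4 % of its J as Q.G. The simulated flask reads 19.1 %.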